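**Plan**

- Retrosynthesis: ring A is cut at C4a–C8a and C7–C8, giving a 2-alkyl-4-methoxyfuran and an ethynyl group on C1. Then C1–aryl (arylcopper on a bromoallene), C3–C4 (lactone enolate alkylation) and C1–C2 (enolate acylation) are cut, back to D-tartrate acetonide.
- Forward: the C1–C4 chain is built on the tartrate dioxolane (acylation at C2, CBS reduction with lactonisation, alkylation at C3). The lactone is reduced, the aryl group is placed on C1, and one thermal step closes ring B and builds ring A as its phenol. Deprotection follows.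
- Feature used: ring A has OMe on C6 next to OH on C7, H on C5 and C8, and C4 and C1 on C4a and C8a. This is the pattern left when a 4-methoxyfuran bound through its C2 (becoming C4a) adds an alkyne (becoming C8a and C8) and keeps its ring oxygen on C7.
- Stereochemistry: C2 and C3 are the two carbons of D-tartaric acid, each H replaced with retention (C3 enforced by a cis-fused lactone). C1 comes from a CBS reduction and is relayed to carbon by two anti SN2′ displacements.

Key step: step 12

Remark: plicatic acid numbering (C1–C4, C4a–C8a) is used for the corresponding atoms of all intermediates; C2 and C3 are the dioxolane carbons.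

Assumption: the lithium enolate of the tartrate acetonide is acylated cis to the ester on the neighbouring carbon, as in its known alkylations; the configuration carried forward does not rest on this, because only that epimer can lactonise in step 6.

**Route**

Step 1
Reactants: 1 4-bromofuran-2-carbaldehyde
Product: 2 (4-bromofuran-2-yl)methanol
Conditions: NaBH4, MeOH, 0 °C
Reagents that add atoms: none
Why: Borohydride reduction of an aldehyde, to which the furan ring and the C–Br bond are inert.

Step 2
Reactants: 2 (4-bromofuran-2-yl)methanol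
Product: 3 (4-methoxyfuran-2-yl)methanol
Conditions: NaOMe (3 equiv), CuBr (10 mol %), MeOH/NMP, 100 °C
Reagents that add atoms: sodium methoxide, [Na+].[O-]C
Why: Ullmann-type copper-catalysed methoxylation, a known reaction of 3-bromofurans and 3-bromothiophenes; the hydroxymethyl group is only deprotonated.

Step 3
Reactants: 4 5-bromo-2-hydroxy-3-methoxybenzaldehyde
Product: 6 5-bromo-3-methoxybenzene-1,2-diol, via aryl formate 5 (not isolated)
Conditions: 30% aq. H2O2, 1 M NaOH, 0 °C → rt
Reagents that add atoms: hydrogen peroxide, OO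
Why: Dakin oxidation, in which hydroperoxide adds to the ortho-hydroxy aldehyde, the aryl group migrates to oxygen and the formate is hydrolysed in the basic medium.

Step 4
Reactants: 6 5-bromo-3-methoxybenzene-1,2-diol
Product: 7 1,2-bis(benzyloxy)-5-bromo-3-methoxybenzene
Conditions: BnBr (2.3 equiv), K2CO3, DMF, 50 °C
Reagents that add atoms: benzyl bromide, BrCc1ccccc1
Why: Williamson etherification of both phenols; the benzyl ethers are kept until the final hydrogenolysis.

Step 5
Reactants: 8 dimethyl D-tartrate acetonide; 9 3-(trimethylsilyl)prop-2-ynoic acid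
Product: 12 C2-acylated ynone diester, via acid chloride 10 (not isolated), via lithium enolate 11 (not isolated)
Conditions: 9, (COCl)2, DMF (cat.), CH2Cl2, 0 °C → rt, evaporation; 8, lithium diisopropylamide, THF, −78 °C, 10 min, then cannulated into 10 in THF at −78 °C; AcOH quench at −78 °C
Reagents that add atoms: none
Why: Claisen-type C-acylation of the tartrate acetonide enolate, which resists β-elimination at −78 °C; the acyl group should take the place of the C2 hydrogen (cis to the C3 ester), setting the quaternary C2 relative to the untouched C3.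

Step 6
Reactants: 12 C2-acylated ynone diester
Product: 14 cis-fused bicyclic lactone, via propargylic alcohol 13 (not isolated)
Conditions: (R)-Me-CBS catalyst [(R)-1-methyl-3,3-diphenyltetrahydro-1H,3H-pyrrolo[1,2-c][1,3,2]oxazaborole, 0.2 equiv], catecholborane, CH2Cl2, −78 °C; MeOH; then pyridinium p-toluenesulfonate (cat.), toluene, 60 °C
Reagents that add atoms: none
Why: CBS reduction with the quaternary C2 as the large and the silylalkynyl as the small substituent, so the (R)-catalyst should give the (1S)-alcohol under reagent control; its hydroxyl, cis to the C3 ester, closes the γ-lactone, which tells the two carboxyl groups apart and leaves any C2 epimer behind.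

Step 7
Reactants: 14 cis-fused bicyclic lactone; 3 (4-methoxyfuran-2-yl)methanol
Product: 17 C3-furylmethylated lactone, via furfuryl bromide 15 (not isolated), via lactone enolate 16 (not isolated)
Conditions: 3, PBr3 (0.4 equiv), pyridine (cat.), Et2O, −20 °C, cold NaHCO3 wash, solution used at once; 14, lithium diisopropylamide, THF/DMPU, −78 °C, 5 min, then 15, −78 → −50 °C
Reagents that add atoms: none
Why: Alkylation of an α-alkoxy lactone enolate with a reactive furfuryl bromide; the cis fusion to the acetonide leaves only the convex face open, so the furylmethyl group must take the place of the C3 hydrogen and the C3 quaternary centre is set with retention.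

Step 8
Reactants: 17 C3-furylmethylated lactone
Product: 19 diol with terminal alkyne, via silylalkyne diol 18 (not isolated)
Conditions: NaBH4, MeOH/THF, 0 °C; then K2CO3, MeOH, 0 °C → rt
Reagents that add atoms: none
Why: Borohydride should reduce the strained α-alkoxy lactone much faster than the neopentyl methyl ester on C2, and methanolic carbonate then cleaves the alkynyl C–Si bond; no stereocentre is touched.

Step 9
Reactants: 19 diol with terminal alkyne
Product: 20 primary TBS ether
Conditions: TBSCl (1.1 equiv), imidazole, DMF, 0 °C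
Reagents that add atoms: tert-butyldimethylsilyl chloride, CC(C)(C)[Si](C)(C)Cl
Why: Selective silylation of the primary hydroxyl over the hindered secondary propargylic one, so that only the C1 hydroxyl is activated next.

Step 10
Reactants: 20 primary TBS ether
Product: 22 bromoallene, via propargylic mesylate 21 (not isolated)
Conditions: MsCl, Et3N, CH2Cl2, −20 °C; then LiBr, CuBr·SMe2, THF, rt
Reagents that add atoms: lithium bromide, [Li+].[Br-]
Why: Anti SN2′ displacement of a propargylic mesylate by bromocuprate at the unhindered alkyne terminus, which converts the (1S) centre into the (aS) allene axis (centre-to-axis chirality transfer).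

Step 11
Reactants: 22 bromoallene; 7 1,2-bis(benzyloxy)-5-bromo-3-methoxybenzene
Product: 25 furan–alkyne cycloaddition precursor, via aryl Grignard reagent 23 (not isolated), via arylcopper 24 (not isolated)
Conditions: 7, Mg, THF, 40 °C; CuBr·SMe2, LiBr, THF, −60 °C; then 22, −70 °C → rt
Reagents that add atoms: none
Why: Anti SN2′ (1,3-) substitution of a 1-bromoallene by an arylcopper reagent, the established route to 3-aryl-1-alkynes; the aryl group enters C1 opposite to bromide, so the two anti displacements place it where the C1 oxygen was and should give the (1R) centre of 25.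

Step 12
Reactants: 25 furan–alkyne cycloaddition precursor
Product: 27 ring A phenol of the protected tetralin, via oxanorbornadiene 26 (not isolated)
Conditions: o-dichlorobenzene (degassed), 2,6-di-tert-butyl-4-methylphenol (cat.), 180 °C, sealed tube
Reagents that add atoms: none
Why: The electron-rich 2-alkyl-4-methoxyfuran adds as a diene through its C2 and C5 across the terminal alkyne, which the four-atom tether C4–C3–C2–C1 with its dioxolane ring holds gauche over it; this forms C4a–C8a and C7–C8 and gives the 7-oxanorbornadiene 26. Heterolysis of the C4a–O bond is assisted by the C6 methoxy group through C5=C6, and loss of the C7 proton then aromatises ring A without loss of any atom, so the furan oxygen becomes the C7 hydroxyl. The closest known reaction type is the intramolecular Diels–Alder reaction of donor-substituted furans with tethered alkynes, followed by opening of the oxygen bridge to a phenol. Ring B closes as a six-membered carbocycle through the tether-spanning C4a–C8a bond (fused mode of an intramolecular [4+2] with the tether on a diene terminus), and ring A closes as a six-membered carbocycle through that bond together with C7–C8. No stereocentre is formed, C1–C3 are untouched, and both facial adducts converge on the same arene. The selectivity needed is the direction of bridge opening (C4a–O, not C7–O), which the quaternary C4a and the methoxy-stabilised cation secure, so that OH ends on C7 next to OMe on C6.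

Step 13
Reactants: 27 ring A phenol of the protected tetralin
Product: 29 di-O-benzylplicatic acid, via triol methyl ester 28 (not isolated)
Conditions: 2 M aq. HCl, THF, 40 °C; then LiOH·H2O (excess), THF/H2O, 40 °C; HCl to pH 3
Reagents that add atoms: lithium hydroxide, [Li+].[OH-]
Why: Acid hydrolysis of the strained trans-fused acetonide and the primary silyl ether, then saponification of the α-hydroxy methyl ester; none of C1–C3 can epimerise.

Step 14
Reactants: 29 di-O-benzylplicatic acid
Product: 30 plicatic acid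
Conditions: H2 (1 atm), 10% Pd/C, MeOH (degassed), rt
Reagents that add atoms: none
Why: Hydrogenolysis of the two aryl benzyl ethers over palladium, with no other reducible group present.

**Compound list**

1 | 4-bromofuran-2-carbaldehyde | O=Cc1cc(Br)co1 | starting material
2 | (4-bromofuran-2-yl)methanol | OCc1cc(Br)co1 | intermediate
3 | (4-methoxyfuran-2-yl)methanol | COc1coc(CO)c1 | intermediate
4 | 5-bromo-2-hydroxy-3-methoxybenzaldehyde | COc1cc(Br)cc(C=O)c1O | starting material
5 | 5-bromo-2-hydroxy-3-methoxyphenyl formate | COc1cc(Br)cc(OC=O)c1O | intermediate (not isolated)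
6 | 5-bromo-3-methoxybenzene-1,2-diol | COc1cc(Br)cc(O)c1O | intermediate
7 | 1,2-bis(benzyloxy)-5-bromo-3-methoxybenzene | COc1cc(Br)cc(OCc2ccccc2)c1OCc1ccccc1 | intermediate
8 | dimethyl (4S,5S)-2,2-dimethyl-1,3-dioxolane-4,5-dicarboxylate (D-tartrate acetonide) | COC(=O)[C@H]1OC(C)(C)O[C@@H]1C(=O)OC | starting material
9 | 3-(trimethylsilyl)prop-2-ynoic acid | C[Si](C)(C)C#CC(=O)O | starting material
10 | 3-(trimethylsilyl)prop-2-ynoyl chloride | C[Si](C)(C)C#CC(=O)Cl | intermediate (not isolated)
11 | lithium ester enolate of 8 (C2 trigonal, C3 intact) | COC(O[Li])=C(O1)[C@H](OC1(C)C)C(=O)OC | intermediate (not isolated)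
12 | dimethyl (4R,5S)-2,2-dimethyl-4-[3-(trimethylsilyl)prop-2-ynoyl]-1,3-dioxolane-4,5-dicarboxylate (acyl group cis to the C5 ester) | C[Si](C)(C)C#CC(=O)[C@@](O1)(C(=O)OC)[C@H](OC1(C)C)C(=O)OC | intermediate
13 | dimethyl (4S,5S)-4-[(1S)-1-hydroxy-3-(trimethylsilyl)prop-2-yn-1-yl]-2,2-dimethyl-1,3-dioxolane-4,5-dicarboxylate | C[Si](C)(C)C#C[C@H](O)[C@@](O1)(C(=O)OC)[C@H](OC1(C)C)C(=O)OC | intermediate (not isolated)
14 | methyl (3aS,4S,6aS)-2,2-dimethyl-6-oxo-4-[(trimethylsilyl)ethynyl]tetrahydrofuro[3,4-d][1,3]dioxole-3a(4H)-carboxylate (γ-lactone cis-fused to the acetonide; alkynyl on the convex face, cis to CO2Me) | C[Si](C)(C)C#C[C@H](O2)[C@@](O1)(C(=O)OC)[C@H](OC1(C)C)C2=O | intermediate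
15 | 2-(bromomethyl)-4-methoxyfuran | COc1coc(CBr)c1 | intermediate (not isolated)
16 | lithium enolate of lactone 14 (C3 trigonal) | C[Si](C)(C)C#C[C@H](O2)[C@@](O1)(C(=O)OC)C(OC1(C)C)=C2O[Li] | intermediate (not isolated)
17 | methyl (3aS,4S,6aS)-6a-[(4-methoxyfuran-2-yl)methyl]-2,2-dimethyl-6-oxo-4-[(trimethylsilyl)ethynyl]tetrahydrofuro[3,4-d][1,3]dioxole-3a(4H)-carboxylate | C[Si](C)(C)C#C[C@H](O2)[C@@](O1)(C(=O)OC)[C@](OC1(C)C)(C2=O)Cc1cc(OC)co1 | intermediate
18 | methyl (4S,5R)-5-(hydroxymethyl)-4-[(1S)-1-hydroxy-3-(trimethylsilyl)prop-2-yn-1-yl]-5-[(4-methoxyfuran-2-yl)methyl]-2,2-dimethyl-1,3-dioxolane-4-carboxylate | C[Si](C)(C)C#C[C@H](O)[C@@](O1)(C(=O)OC)[C@](OC1(C)C)(CO)Cc1cc(OC)co1 | intermediate (not isolated)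
19 | methyl (4S,5R)-5-(hydroxymethyl)-4-[(1S)-1-hydroxyprop-2-yn-1-yl]-5-[(4-methoxyfuran-2-yl)methyl]-2,2-dimethyl-1,3-dioxolane-4-carboxylate | C#C[C@H](O)[C@@](O1)(C(=O)OC)[C@](OC1(C)C)(CO)Cc1cc(OC)co1 | intermediate
20 | methyl (4S,5R)-5-{[(tert-butyldimethylsilyl)oxy]methyl}-4-[(1S)-1-hydroxyprop-2-yn-1-yl]-5-[(4-methoxyfuran-2-yl)methyl]-2,2-dimethyl-1,3-dioxolane-4-carboxylate | C#C[C@H](O)[C@@](O1)(C(=O)OC)[C@](OC1(C)C)(CO[Si](C)(C)C(C)(C)C)Cc1cc(OC)co1 | intermediate
21 | (1S)-methanesulfonate of 20 | C#C[C@H](OS(C)(=O)=O)[C@@](O1)(C(=O)OC)[C@](OC1(C)C)(CO[Si](C)(C)C(C)(C)C)Cc1cc(OC)co1 | intermediate (not isolated)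
22 | methyl (4S,5R)-4-[(aS)-3-bromopropa-1,2-dien-1-yl]-5-{[(tert-butyldimethylsilyl)oxy]methyl}-5-[(4-methoxyfuran-2-yl)methyl]-2,2-dimethyl-1,3-dioxolane-4-carboxylate | Br[CH]=[C@@]=[CH][C@@](O1)(C(=O)OC)[C@](OC1(C)C)(CO[Si](C)(C)C(C)(C)C)Cc1cc(OC)co1 | intermediate
23 | [3,4-bis(benzyloxy)-5-methoxyphenyl]magnesium bromide | COc1cc([Mg]Br)cc(OCc2ccccc2)c1OCc1ccccc1 | intermediate (not isolated)
24 | [3,4-bis(benzyloxy)-5-methoxyphenyl]copper | COc1cc([Cu])cc(OCc2ccccc2)c1OCc1ccccc1 | intermediate (not isolated)
25 | methyl (4S,5R)-4-{(1R)-1-[3,4-bis(benzyloxy)-5-methoxyphenyl]prop-2-yn-1-yl}-5-{[(tert-butyldimethylsilyl)oxy]methyl}-5-[(4-methoxyfuran-2-yl)methyl]-2,2-dimethyl-1,3-dioxolane-4-carboxylate | C#C[C@H](c1cc(OCc4ccccc4)c(OCc4ccccc4)c(OC)c1)[C@@](O3)(C(=O)OC)[C@](OC3(C)C)(CO[Si](C)(C)C(C)(C)C)Cc1cc(OC)co1 | intermediate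
26 | 4a,7-oxygen-bridged adduct (7-oxanorbornadiene with C5=C6(OMe) and C8=C8a, fused to ring B; both bridgehead configurations) | COC1=CC23OC1C=C2[C@H](c1cc(OCc4ccccc4)c(OCc4ccccc4)c(OC)c1)[C@@](O5)(C(=O)OC)[C@](OC5(C)C)(CO[Si](C)(C)C(C)(C)C)C3 | intermediate (not isolated)
27 | methyl (1S,2S,3R)-1-[3,4-bis(benzyloxy)-5-methoxyphenyl]-3-{[(tert-butyldimethylsilyl)oxy]methyl}-7-hydroxy-2,3-(isopropylidenedioxy)-6-methoxy-1,2,3,4-tetrahydronaphthalene-2-carboxylate | COc1cc2c(cc1O)[C@H](c1cc(OCc4ccccc4)c(OCc4ccccc4)c(OC)c1)[C@@](O3)(C(=O)OC)[C@](OC3(C)C)(CO[Si](C)(C)C(C)(C)C)C2 | intermediate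
28 | methyl (1S,2S,3R)-1-[3,4-bis(benzyloxy)-5-methoxyphenyl]-2,3,7-trihydroxy-3-(hydroxymethyl)-6-methoxy-1,2,3,4-tetrahydronaphthalene-2-carboxylate | COc1cc2c(cc1O)[C@H](c1cc(OCc4ccccc4)c(OCc4ccccc4)c(OC)c1)[C@@](O)(C(=O)OC)[C@](O)(CO)C2 | intermediate (not isolated)
29 | (1S,2S,3R)-1-[3,4-bis(benzyloxy)-5-methoxyphenyl]-2,3,7-trihydroxy-3-(hydroxymethyl)-6-methoxy-1,2,3,4-tetrahydronaphthalene-2-carboxylic acid | COc1cc2c(cc1O)[C@H](c1cc(OCc4ccccc4)c(OCc4ccccc4)c(OC)c1)[C@@](O)(C(=O)O)[C@](O)(CO)C2 | intermediate
30 | plicatic acid (C1 S, C2 S, C3 R by the CIP rules for the structure given) | COc1cc2c(cc1O)[C@H](c1cc(O)c(O)c(OC)c1)[C@@](O)(C(=O)O)[C@](O)(CO)C2 | target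

**Step count and risks**

Total steps: 14. Longest linear sequence: 10 steps (8 to 30, steps 5–14).

Step 7. What may go wrong: β-elimination of the lactone enolate with opening of the dioxolane ring, or alkylation on the crowded convex face so slow that the labile bromide decomposes first. Fallback, from 8 back to 17: the two enolate reactions are run in the opposite order. Enolate 11 is alkylated with 15 (lithium diisopropylamide, THF/HMPA, −78 °C), a reaction known for this enolate with benzylic bromides and expected cis to the neighbouring ester, to give dimethyl (4S,5S)-4-[(4-methoxyfuran-2-yl)methyl]-2,2-dimethyl-1,3-dioxolane-4,5-dicarboxylate F1. A second deprotonation gives its lithium enolate F2, which is acylated with 10 on the face away from the furylmethyl group to give the ynone F3. CBS reduction as in step 6 gives the (1S)-alcohol F4, whose hydroxyl can reach the C3 ester only in the desired C2 epimer and then closes to 17. In this order the C3 configuration rests on the facial preference of the first alkylation and no longer on a ring constraint.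

Step 11. What may go wrong: attack of the arylcopper at the brominated carbon instead of the neopentyl-like C1 (arylallene formation), or partial loss of the axis-to-centre chirality transfer. Fallback, from 17 back to 25: a stereoconvergent radical cross-coupling replaces the SN2′ step. 17 is reduced as in step 8 but worked up before the carbonate treatment, so that 18 is isolated, and silylation as in step 9 gives the silylalkyne TBS ether F5. Appel bromination (CBr4, PPh3, CH2Cl2) gives the propargylic bromide F6, whose C1 epimers are of no consequence, and 23 is transmetalated with ZnBr2 to the arylzinc bromide F7. Nickel-catalysed stereoconvergent Negishi arylation of F6 with F7 gives the C-silylated alkyne F8; the conditions are NiCl2·DME with 2,6-bis[(4S)-4-isopropyl-4,5-dihydrooxazol-2-yl]pyridine or its enantiomer, chosen for the C1 configuration of 25, in DME at −20 °C. K2CO3 in MeOH then gives 25.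

Step 12. What may go wrong: cycloaddition of the unactivated terminal alkyne too slow at temperatures the methoxyfuran tolerates, or cycloreversion outrunning the bridge opening. Fallback, from 25 back to 30: the dienophile is activated by a halogen that is removed at the end. Bromination of the alkyne terminus (N-bromosuccinimide, AgNO3 cat., acetone) gives the 1-bromoalkyne F9, whose electron-withdrawing halogen lowers the alkyne LUMO. Heating gives the bromo-substituted bridged adduct F10 and, after the same bridge opening, the 8-bromo-7-phenol F11. Hydrolysis as in step 13 proceeds through the bromo triol ester F12 to the bromo acid F13, and hydrogenolysis over Pd/C with Et3N removes the C8 bromine together with the benzyl groups to give 30.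

Further compounds
F1 | step 7 | dimethyl (4S,5S)-4-[(4-methoxyfuran-2-yl)methyl]-2,2-dimethyl-1,3-dioxolane-4,5-dicarboxylate | COC(=O)[C@@H](O1)[C@](OC1(C)C)(C(=O)OC)Cc1cc(OC)co1
F2 | step 7 | lithium ester enolate of F1 | COC(O[Li])=C(O1)[C@](OC1(C)C)(C(=O)OC)Cc1cc(OC)co1
F3 | step 7 | dimethyl (4R,5S)-5-[(4-methoxyfuran-2-yl)methyl]-2,2-dimethyl-4-[3-(trimethylsilyl)prop-2-ynoyl]-1,3-dioxolane-4,5-dicarboxylate | C[Si](C)(C)C#CC(=O)[C@@](O1)(C(=O)OC)[C@](OC1(C)C)(C(=O)OC)Cc1cc(OC)co1
F4 | step 7 | dimethyl (4S,5S)-4-[(1S)-1-hydroxy-3-(trimethylsilyl)prop-2-yn-1-yl]-5-[(4-methoxyfuran-2-yl)methyl]-2,2-dimethyl-1,3-dioxolane-4,5-dicarboxylate | C[Si](C)(C)C#C[C@H](O)[C@@](O1)(C(=O)OC)[C@](OC1(C)C)(C(=O)OC)Cc1cc(OC)co1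
F5 | step 11 | primary TBS ether of 18 | C[Si](C)(C)C#C[C@H](O)[C@@](O1)(C(=O)OC)[C@](OC1(C)C)(CO[Si](C)(C)C(C)(C)C)Cc1cc(OC)co1
F6 | step 11 | C1 bromide derived from F5 (both C1 epimers) | C[Si](C)(C)C#CC(Br)[C@@](O1)(C(=O)OC)[C@](OC1(C)C)(CO[Si](C)(C)C(C)(C)C)Cc1cc(OC)co1
F7 | step 11 | [3,4-bis(benzyloxy)-5-methoxyphenyl]zinc bromide | COc1cc([Zn]Br)cc(OCc2ccccc2)c1OCc1ccccc1
F8 | step 11 | C-trimethylsilyl derivative of 25 | C[Si](C)(C)C#C[C@H](c1cc(OCc4ccccc4)c(OCc4ccccc4)c(OC)c1)[C@@](O3)(C(=O)OC)[C@](OC3(C)C)(CO[Si](C)(C)C(C)(C)C)Cc1cc(OC)co1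
F9 | step 12 | 1-bromoalkyne derived from 25 | BrC#C[C@H](c1cc(OCc4ccccc4)c(OCc4ccccc4)c(OC)c1)[C@@](O3)(C(=O)OC)[C@](OC3(C)C)(CO[Si](C)(C)C(C)(C)C)Cc1cc(OC)co1
F10 | step 12 | 8-bromo analogue of bridged adduct 26 | COC1=CC23OC1C(Br)=C2[C@H](c1cc(OCc4ccccc4)c(OCc4ccccc4)c(OC)c1)[C@@](O5)(C(=O)OC)[C@](OC5(C)C)(CO[Si](C)(C)C(C)(C)C)C3
F11 | step 12 | 8-bromo analogue of 27 | COc1cc2c(c(Br)c1O)[C@H](c1cc(OCc4ccccc4)c(OCc4ccccc4)c(OC)c1)[C@@](O3)(C(=O)OC)[C@](OC3(C)C)(CO[Si](C)(C)C(C)(C)C)C2
F12 | step 12 | 8-bromo analogue of 28 | COc1cc2c(c(Br)c1O)[C@H](c1cc(OCc4ccccc4)c(OCc4ccccc4)c(OC)c1)[C@@](O)(C(=O)OC)[C@](O)(CO)C2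
F13 | step 12 | 8-bromo analogue of 29 | COc1cc2c(c(Br)c1O)[C@H](c1cc(OCc4ccccc4)c(OCc4ccccc4)c(OC)c1)[C@@](O)(C(=O)O)[C@](O)(CO)C2
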